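**Plan**
1. Retrosynthetic cuts: (i) O–C7 of the oxolane ring C7–O–C9'–C8'–C8, going back to a plain C7H2 benzyl group; (ii) O–C7' of the other oxolane ring C7'–O–C9–C8–C8'; (iii) C7'–C8' (aldol) and C7–C8 (alkylation). What remains is the chain C9'–C8'(OH)–C8–C9 of (S)-malic acid and two syringyl C1 units.
2. Enabling feature: C7 is para to the free 4-OH of its syringyl ring, so loss of two H turns C7 into the terminus of a p-quinone methide. The oxygen of C9'H2OH lies four bonds from C7 (O–C9'–C8'–C8–C7), on the same face of the finished ring. This is how furofuran rings are presumed to close in lignan biosynthesis.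
3. Forward order: C8 benzylation of malate, acetal formation, C8' aldol, LiAlH4, acid closure of ring C7'–O–C9–C8–C8' (first ring), release of one phenol, Ag2O dehydrogenation with 1,6-addition (second and last ring), desilylation.
4. Stereochemistry: C8' comes from (S)-malate and is stored in a tert-butyl acetal while it becomes quaternary. C8 is set by anti alkylation of the malate dianion. C7' and C7 are set by substrate control in the two ring closures, with both aryl groups on the convex face.
5. Helper groups: Bn on the C7 ring and TIPS on the C7' ring, so that only the C7 ring is a free phenol when the oxidant acts.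

Key step: step 11

Remark on locants: C7/C8/C9 denote the half with the bridgehead H, and C7'/C8'/C9' the half whose bridgehead carries the OH. In these locants the target is 7S,8R,7'R,8'S.
Remark on 10, 11 and 12: these are carried as mixtures of C7' epimers, because step 9 erases and resets this centre. Their SMILES leave it open on purpose.

**Step 1**
Reactants: 1 syringyl alcohol
Product: 2 4-(benzyloxy)-3,5-dimethoxybenzyl alcohol
Conditions: BnBr, K2CO3, DMF, rt
Reagents that add atoms: benzyl bromide, BrCc1ccccc1
Why: Williamson ether synthesis; K2CO3 deprotonates only the phenol, so the phenoxide is benzylated and the benzylic alcohol stays free.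

**Step 2**
Reactants: 2 4-(benzyloxy)-3,5-dimethoxybenzyl alcohol
Product: 3 4-(benzyloxy)-3,5-dimethoxybenzyl bromide
Conditions: PBr3 (0.4 equiv), Et2O, 0 °C
Reagents that add atoms: phosphorus tribromide, BrP(Br)Br
Why: Bromide substitution of a primary benzylic alcohol through its phosphite ester is standard for trialkoxybenzyl alcohols, and the aryl benzyl ether should survive at 0 °C.

**Step 3**
Reactants: 4 diethyl (S)-malate; 3 4-(benzyloxy)-3,5-dimethoxybenzyl bromide
Product: 5 diethyl (2S,3R)-3-arylmethyl-2-hydroxybutanedioate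
Conditions: LiHMDS (2.1 equiv), THF, −78 → −20 °C; 3, −78 → 0 °C; AcOH quench
Reagents that add atoms: none
Why: Fráter–Seebach alkylation; the chelated alkoxide–enolate dianion is attacked by the benzylic bromide anti to the C8' oxygen, which sets C8 (3R) relative to the malate centre.

**Step 4**
Reactants: 5 diethyl (2S,3R)-3-arylmethyl-2-hydroxybutanedioate
Product: 6 (2S,3R)-3-arylmethyl-2-hydroxybutanedioic acid
Conditions: KOH, H2O–dioxane, rt; then HCl to pH 1
Reagents that add atoms: potassium hydroxide, [K+].[OH-]
Why: Saponification of both esters at room temperature; the carboxylates formed resist enolisation, so C8 and C8' should keep their configuration.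

**Step 5**
Reactants: 6 (2S,3R)-3-arylmethyl-2-hydroxybutanedioic acid
Product: 7 cis-2-tert-butyl-dioxolanone acid
Conditions: t-BuCHO, TsOH·H2O (cat.), H2SO4 (cat.), CH2Cl2–pentane, reflux, water separator
Reagents that add atoms: pivalaldehyde, CC(C)(C)C=O
Why: Acetalisation of the α-hydroxy acid unit (self-regeneration of stereocentres); the five-membered dioxolanone is preferred to the six-membered dioxanone, and thermodynamic control favours the cis isomer, whose new acetal centre stores the C8' configuration.

**Step 6**
Reactants: 8 syringaldehyde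
Product: 9 3,5-dimethoxy-4-(triisopropylsilyloxy)benzaldehyde
Conditions: TIPSCl, imidazole, DMAP (cat.), DMF, rt → 40 °C
Reagents that add atoms: triisopropylsilyl chloride, CC(C)[Si](Cl)(C(C)C)C(C)C
Why: Imidazole-promoted O-silylation of a phenol; the bulky silyl ether is chosen because it should outlast LiAlH4, catalytic acid, H2/Pd and Ag2O.

**Step 7**
Reactants: 7 cis-2-tert-butyl-dioxolanone acid; 9 3,5-dimethoxy-4-(triisopropylsilyloxy)benzaldehyde
Product: 11 spiro dioxolanone–butyrolactone, via aldol hydroxy acid 10 (not isolated)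
Conditions: LiHMDS (2.2 equiv), THF, −78 °C; 9, −78 °C; AcOH quench; crude, TsOH (cat.), CH2Cl2, rt
Reagents that add atoms: none
Why: Aldol addition of a dioxolanone enolate; the carboxylate shields C8 from enolisation, the aldehyde attacks anti to the tert-butyl group so that C7' takes the place of the former H and C8' becomes quaternary with retention, the C7' carbinol configuration is left open because step 9 resets it, and γ-lactonisation of 10 onto the C9 acid shuts off retro-aldol cleavage.

**Step 8**
Reactants: 11 spiro dioxolanone–butyrolactone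
Product: 12 tetraol
Conditions: LiAlH4 (excess), THF, 0 °C → rt; H2O/NaOH work-up
Reagents that add atoms: none
Why: LiAlH4 reduction takes the γ-lactone and the dioxolanone carbonyl to primary alcohols and thereby unravels the acetal, while the aryl benzyl ether, the TIPS ether and C8/C8' are untouched.

**Step 9**
Reactants: 12 tetraol
Product: 13 (2R,3S,4S)-2-aryl-4-arylmethyl-3-(hydroxymethyl)oxolan-3-ol
Conditions: CSA (10 mol %), CH2Cl2, 0 °C → rt, short contact time
Reagents that add atoms: none
Why: Acid-catalysed dehydrative cycloetherification (SN1); only the electron-rich benzylic C7' carbinol ionises, only the C9 hydroxyl can close a five-membered ring on C7', and both carbinol epimers should converge on the isomer with the aryl group trans to C9'H2OH and to the C8 benzyl group (cis to the small OH), which sets C7' as R.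

**Step 10**
Reactants: 13 (2R,3S,4S)-2-aryl-4-arylmethyl-3-(hydroxymethyl)oxolan-3-ol
Product: 14 monophenol
Conditions: H2 (1 atm), 10% Pd/C, EtOAc, rt, stopped after one equivalent of H2
Reagents that add atoms: none
Why: Hydrogenolysis of an aryl benzyl ether over Pd/C is much faster than cleavage of the hindered C7'–O bond next to quaternary C8', and the silyl ether is inert.

**Step 11**
Reactants: 14 monophenol
Product: 16 4'-O-TIPS-8'-hydroxysyringaresinol, via p-quinone methide 15 (not isolated)
Conditions: Ag2O (2 equiv), 4 Å MS, CH2Cl2, rt, dark; filtration; PPTS (cat.), rt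
Reagents that add atoms: none
Why: Ag2O removes the phenolic H and one benzylic C7–H (two electrons, two protons) from the only free phenol to give p-quinone methide 15, the electrophile presumed to close the furofuran rings in biosynthesis, and the C9' hydroxyl then adds to C7 in a 1,6-(oxa-Michael) addition driven by rearomatisation. The closest known reaction type is the Ag2O or quinone dehydrogenation of 4-alkyl-2,6-dimethoxyphenols to p-quinone methides followed by capture with alcohols or internal nucleophiles. The ring closes in the 5-exo-trig mode, with C7 inside the new ring and the C7=C1 bond exocyclic to it. C7 is the only new stereocentre: the C7 arm and C9'H2OH are already cis on the first ring, so only the cis-fused bicycle can form, and the aryl group takes the convex face because the other orientation presses the quinoid ring against C9H2; since the addition is reversible through 15 under the trace acid, the more stable exo (7S) isomer should accumulate. The step needs chemoselectivity between the two syringyl rings and between C7–H and the ether-activated C7'–H, which the TIPS ether secures because Ag2O attacks only free phenols. It also needs site selectivity among the hydroxyl groups, which ring size secures (C8'–OH could only give an oxetane), and the intramolecular capture should outrun tautomerisation of 15 to the styrene.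

**Step 12**
Reactants: 16 4'-O-TIPS-8'-hydroxysyringaresinol
Product: 17 8-hydroxysyringaresinol
Conditions: TBAF (1.1 equiv), AcOH (1.2 equiv), THF, 0 °C
Reagents that add atoms: none
Why: Fluoride cleavage of an aryl silyl ether; AcOH buffers the phenoxide so that no base-induced ring opening through a quinone methide occurs and no stereocentre is touched.

**Compound list**
1 | 4-(hydroxymethyl)-2,6-dimethoxyphenol (syringyl alcohol) | COc1cc(CO)cc(OC)c1O | starting material
2 | [4-(benzyloxy)-3,5-dimethoxyphenyl]methanol | COc1cc(CO)cc(OC)c1OCc1ccccc1 | intermediate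
3 | 2-(benzyloxy)-5-(bromomethyl)-1,3-dimethoxybenzene | COc1cc(CBr)cc(OC)c1OCc1ccccc1 | intermediate
4 | diethyl (S)-malate | CCOC(=O)C[C@H](O)C(=O)OCC | starting material
5 | diethyl (2S,3R)-3-{[4-(benzyloxy)-3,5-dimethoxyphenyl]methyl}-2-hydroxybutanedioate | CCOC(=O)[C@@H](O)[C@@H](Cc1cc(OC)c(OCc2ccccc2)c(OC)c1)C(=O)OCC | intermediate
6 | (2S,3R)-3-{[4-(benzyloxy)-3,5-dimethoxyphenyl]methyl}-2-hydroxybutanedioic acid | OC(=O)[C@@H](O)[C@@H](Cc1cc(OC)c(OCc2ccccc2)c(OC)c1)C(O)=O | intermediate
7 | (2R)-3-[4-(benzyloxy)-3,5-dimethoxyphenyl]-2-[(2S,4S)-2-tert-butyl-5-oxo-1,3-dioxolan-4-yl]propanoic acid (tert-butyl and side chain cis) | CC(C)(C)[C@@H]1OC(=O)[C@@H](O1)[C@@H](Cc2cc(OC)c(OCc3ccccc3)c(OC)c2)C(O)=O | intermediate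
8 | 4-hydroxy-3,5-dimethoxybenzaldehyde (syringaldehyde) | COc1cc(C=O)cc(OC)c1O | starting material
9 | 3,5-dimethoxy-4-[(triisopropylsilyl)oxy]benzaldehyde | COc1cc(C=O)cc(OC)c1O[Si](C(C)C)(C(C)C)C(C)C | intermediate
10 | (2R)-3-[4-(benzyloxy)-3,5-dimethoxyphenyl]-2-[(2S,4R)-2-tert-butyl-4-{hydroxy[3,5-dimethoxy-4-(triisopropylsilyloxy)phenyl]methyl}-5-oxo-1,3-dioxolan-4-yl]propanoic acid (C7' epimers) | CC(C)(C)[C@@H]1OC(=O)[C@](O1)(C(O)c1cc(OC)c(O[Si](C(C)C)(C(C)C)C(C)C)c(OC)c1)[C@@H](Cc1cc(OC)c(OCc2ccccc2)c(OC)c1)C(O)=O | intermediate (not isolated)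
11 | (2S,5R,9R)-9-{[4-(benzyloxy)-3,5-dimethoxyphenyl]methyl}-2-tert-butyl-6-[3,5-dimethoxy-4-(triisopropylsilyloxy)phenyl]-1,3,7-trioxaspiro[4.4]nonane-4,8-dione (C6 = C7' epimers) | CC(C)(C)[C@@H]1OC(=O)[C@]2(O1)C(c1cc(OC)c(O[Si](C(C)C)(C(C)C)C(C)C)c(OC)c1)OC(=O)[C@@H]2Cc1cc(OC)c(OCc2ccccc2)c(OC)c1 | intermediate
12 | (2S,3S)-3-{[4-(benzyloxy)-3,5-dimethoxyphenyl]methyl}-2-{hydroxy[3,5-dimethoxy-4-(triisopropylsilyloxy)phenyl]methyl}butane-1,2,4-triol (C7' epimers) | OC[C@](O)(C(O)c1cc(OC)c(O[Si](C(C)C)(C(C)C)C(C)C)c(OC)c1)[C@H](CO)Cc1cc(OC)c(OCc2ccccc2)c(OC)c1 | intermediate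
13 | (2R,3S,4S)-4-{[4-(benzyloxy)-3,5-dimethoxyphenyl]methyl}-2-[3,5-dimethoxy-4-(triisopropylsilyloxy)phenyl]-3-(hydroxymethyl)oxolan-3-ol | OC[C@]1(O)[C@@H](c2cc(OC)c(O[Si](C(C)C)(C(C)C)C(C)C)c(OC)c2)OC[C@@H]1Cc1cc(OC)c(OCc2ccccc2)c(OC)c1 | intermediate
14 | (2R,3S,4S)-4-[(4-hydroxy-3,5-dimethoxyphenyl)methyl]-2-[3,5-dimethoxy-4-(triisopropylsilyloxy)phenyl]-3-(hydroxymethyl)oxolan-3-ol | OC[C@]1(O)[C@@H](c2cc(OC)c(O[Si](C(C)C)(C(C)C)C(C)C)c(OC)c2)OC[C@@H]1Cc1cc(OC)c(O)c(OC)c1 | intermediate
15 | p-quinone methide of 14: 4-(oxolan-3-ylmethylidene)-2,6-dimethoxycyclohexa-2,5-dien-1-one with the oxolane substituents of 14 unchanged | OC[C@]1(O)[C@@H](c2cc(OC)c(O[Si](C(C)C)(C(C)C)C(C)C)c(OC)c2)OC[C@@H]1C=C1C=C(OC)C(=O)C(OC)=C1 | intermediate (not isolated)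
16 | (7S,8R,7'R,8'S)-8'-hydroxysyringaresinol 4'-O-triisopropylsilyl ether (silyl ether on the aryl ring at C7') | COc1cc([C@H]2OC[C@]3(O)[C@@H](c4cc(OC)c(O[Si](C(C)C)(C(C)C)C(C)C)c(OC)c4)OC[C@H]23)cc(OC)c1O | intermediate
17 | 8-hydroxysyringaresinol | COc1cc([C@H]2OC[C@]3(O)[C@@H](c4cc(OC)c(O)c(OC)c4)OC[C@H]23)cc(OC)c1O | target

**Step count**
Total steps: 12. Longest linear sequence: 11 (steps 1–5 and 7–12).

**Steps most likely to fail**

**Step 11.** The quinone methide may tautomerise to the styrene before the neopentyl-type alcohol adds. The product may be dehydrogenated further at C7, or facial selectivity at C7 may be incomplete.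
- Fallback: oxidation and ring closure are separated. From 14, dehydrogenation with DDQ in methanol lets the solvent capture the quinone methide at once, giving the stable 7-methoxy ether F1 (C7 epimers).
- CSA in CH2Cl2 then exchanges methoxide for the internal C9' hydroxyl by SN1 transetherification under thermodynamic control. The route is rejoined at 16.

**Step 7.** Addition of the hindered, fully substituted enolate to the aldehyde may be slow, and the aldolate may revert by retro-aldol cleavage before lactonisation.
- Fallback: the reversible aldol is replaced by an irreversible SN2 alkylation. From 7, the same dianion is alkylated with bromide 3, again anti to the tert-butyl group, to give the dibenzyl dioxolanone acid F2.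
- LiAlH4 gives the triol F3, and hydrogenolysis (no benzylic C–O ring bond is present at this stage) gives the bisphenol triol F4.
- Two-fold Ag2O dehydrogenation to the bis(quinone methide) follows. Each methide carbon can be reached through a five-membered transition state by only one primary hydroxyl, so both rings should close. The route is rejoined at 17.

**Step 9.** The C7' cation may be consumed by irreversible Friedel–Crafts attack of the pendant electron-rich arene (aryltetralin formation) or by a pinacol-type shift from C8'. Facial selectivity at C7' may also be poor.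
- Fallback: the cation is replaced by a neutral quinone methide. From 12, TBAF/AcOH frees the phenol of the C7' ring to give the p-hydroxybenzyl alcohol F5.
- F5 should lose water with PPTS or on silica through the neutral p-quinone methide, an electrophile too weak for arene alkylation. The C9 hydroxyl adds to it to give the oxolane phenol F6.
- Phenoxide-selective silylation (TIPSCl, DBU, 1 equiv each) rejoins the route at 13.

**Further compounds**
F1 | step 11 | (2R,3S,4R)-4-[(4-hydroxy-3,5-dimethoxyphenyl)(methoxy)methyl]-2-[3,5-dimethoxy-4-(triisopropylsilyloxy)phenyl]-3-(hydroxymethyl)oxolan-3-ol (C7 epimers) | OC[C@]1(O)[C@@H](c2cc(OC)c(O[Si](C(C)C)(C(C)C)C(C)C)c(OC)c2)OC[C@@H]1C(OC)c1cc(OC)c(O)c(OC)c1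
F2 | step 7 | (2R)-3-[4-(benzyloxy)-3,5-dimethoxyphenyl]-2-[2-tert-butyl-4-{[4-(benzyloxy)-3,5-dimethoxyphenyl]methyl}-5-oxo-1,3-dioxolan-4-yl]propanoic acid (new benzyl group anti to tert-butyl) | CC(C)(C)[C@@H]1OC(=O)[C@](O1)(Cc1cc(OC)c(OCc2ccccc2)c(OC)c1)[C@@H](Cc1cc(OC)c(OCc2ccccc2)c(OC)c1)C(O)=O
F3 | step 7 | (2S,3S)-2,3-bis{[4-(benzyloxy)-3,5-dimethoxyphenyl]methyl}butane-1,2,4-triol | OC[C@](O)(Cc1cc(OC)c(OCc2ccccc2)c(OC)c1)[C@H](CO)Cc1cc(OC)c(OCc2ccccc2)c(OC)c1
F4 | step 7 | (2S,3S)-2,3-bis[(4-hydroxy-3,5-dimethoxyphenyl)methyl]butane-1,2,4-triol | OC[C@](O)(Cc1cc(OC)c(O)c(OC)c1)[C@H](CO)Cc1cc(OC)c(O)c(OC)c1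
F5 | step 9 | (2S,3S)-3-{[4-(benzyloxy)-3,5-dimethoxyphenyl]methyl}-2-[hydroxy(4-hydroxy-3,5-dimethoxyphenyl)methyl]butane-1,2,4-triol (C7' epimers) | OC[C@](O)(C(O)c1cc(OC)c(O)c(OC)c1)[C@H](CO)Cc1cc(OC)c(OCc2ccccc2)c(OC)c1
F6 | step 9 | (2R,3S,4S)-4-{[4-(benzyloxy)-3,5-dimethoxyphenyl]methyl}-2-(4-hydroxy-3,5-dimethoxyphenyl)-3-(hydroxymethyl)oxolan-3-ol | OC[C@]1(O)[C@@H](c2cc(OC)c(O)c(OC)c2)OC[C@@H]1Cc1cc(OC)c(OCc2ccccc2)c(OC)c1
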